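**Retrosynthetic overview**
1. Ring numbering: C1 = lactone OCH, C2=C3(Me), C4, C5=C6, C7(OH)Me, C8, C9, C10–C11(Me) oxirane, C12 (OAc), C13, C14 = ring-fusion CH. The feature used: C12 is bonded to the methyl-bearing oxirane carbon C11, and the two macro-ring bonds at the oxirane (C9–C10 and C11–C12) are cis. Oxirane plus CHOAc is therefore the retron of a (Z)-2-methyl allylic alcohol.
2. Ring B (14-membered carbocycle) is disconnected at C11–C12: Ni/Cr-mediated addition of the (Z)-2-iodoalkene (C10=C11) to the C12 aldehyde of a seco iodo aldehyde that already holds ring A.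
3. Ring A (cis-fused α-methylene-γ-lactone at C1/C14) comes from catalytic asymmetric 2-(methoxycarbonyl)allylation of a C1 enal with a γ-substituted allyl bromide made from methyl acrylate, then lactonization.
4. C5=C6 comes from cross-metathesis of an (S)-linalool-derived iodo dienol (C6–C11, C7 from the chiral pool) with (E)-3-methylhexa-2,5-dien-1-ol (C1–C5).
5. Ring order: A (lactone), then B (macrocycle, key step), then C (oxirane, hydroxyl-directed), then acetylation.

Key step: step 13

Assumption: in the two ligand-controlled carbonyl additions (steps 10 and 13) the ligand enantiomer named is taken to deliver the stated aldehyde face; if a model aldehyde shows the opposite sense, the antipodal ligand is used with no other change.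

**Step 1**
Reactants: 1 (S)-linalool
Product: 2 (3S)-3,7-dimethyl-3-(triethylsilyloxy)octa-1,6-diene
Conditions: TESOTf, 2,6-lutidine, CH2Cl2, −78 → 0 °C
Reagents that add atoms: triethylsilyl trifluoromethanesulfonate, CC[Si](CC)(CC)OS(=O)(=O)C(F)(F)F
Why: Silyl triflate with a hindered pyridine base silylates the tertiary allylic alcohol without ionization, and the ether prevents lactol formation in steps 2 and 3 while leaving C7 untouched.

**Step 2**
Reactants: 2 (3S)-3,7-dimethyl-3-(triethylsilyloxy)octa-1,6-diene
Product: 4 (S)-4-methyl-4-(triethylsilyloxy)hex-5-enal, via secondary ozonide 3 (not isolated)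
Conditions: O3, CH2Cl2, −78 °C (Sudan Red 7B end point); then PPh3, −78 °C → rt
Reagents that add atoms: ozone, [O-][O+]=O
Why: Chemoselective ozonolysis, in which the electron-rich trisubstituted alkene is cleaved far faster than the vinyl group deactivated by the allylic silyloxy substituent, the dye marking the end point and PPh3 reducing the ozonide to the aldehyde.

**Step 3**
Reactants: 4 (S)-4-methyl-4-(triethylsilyloxy)hex-5-enal; 5 ethyltriphenylphosphonium bromide
Product: 9 (3S,6Z)-7-iodo-3-methyl-3-(triethylsilyloxy)octa-1,6-diene, via ethylidene ylide 6 (not isolated), via iodoethylphosphonium iodide 7 (not isolated), via iodoethylidene ylide 8 (not isolated)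
Conditions: 5, n-BuLi, THF, 0 °C → rt; I2, −78 °C; NaN(SiMe3)2, −78 → −20 °C; then 4, −78 → −20 °C
Reagents that add atoms: iodine, II
Why: Stork–Zhao-type α-iodoalkylidene Wittig olefination, in which the non-stabilized iodo ylide adds under kinetic control through the cis-oxaphosphetane that places iodine cis to the alkyl chain and so gives the (Z)-2-iodoalk-2-ene.

**Step 4**
Reactants: 9 (3S,6Z)-7-iodo-3-methyl-3-(triethylsilyloxy)octa-1,6-diene
Product: 10 (3S,6Z)-7-iodo-3-methylocta-1,6-dien-3-ol
Conditions: Bu4NF, THF, 0 °C → rt
Reagents that add atoms: none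
Why: Fluoride cleaves the tertiary triethylsilyl ether and frees the carbinol that assists the cross-metathesis, the alkenyl iodide being stable to fluoride at this temperature.

**Step 5**
Reactants: 11 pent-1-en-4-yne
Product: 14 (E)-3-methylhexa-2,5-dien-1-ol, via alkenylalane 12 (not isolated), via lithium alanate 13 (not isolated)
Conditions: Me3Al, Cp2ZrCl2 (cat.), CH2Cl2, 0 °C → rt; n-BuLi, THF, −78 °C; (CH2O)n, → rt
Reagents that add atoms: trimethylaluminium, C[Al](C)C; formaldehyde (as paraformaldehyde), C=O
Why: Negishi zirconium-catalysed carboalumination adds methyl and aluminium syn across the terminal alkyne only (aluminium on the terminal carbon), and the alanate adds to formaldehyde with retention, which fixes the E-trisubstituted allylic alcohol.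

**Step 6**
Reactants: 10 (3S,6Z)-7-iodo-3-methylocta-1,6-dien-3-ol; 14 (E)-3-methylhexa-2,5-dien-1-ol
Product: 15 (2E,5E,7S,10Z)-11-iodo-3,7-dimethyldodeca-2,5,10-triene-1,7-diol
Conditions: 14 (3 equiv), second-generation Hoveyda–Grubbs catalyst (5 mol %), 1,4-benzoquinone (10 mol %), CH2Cl2, 40 °C
Reagents that add atoms: none
Why: Olefin cross-metathesis between the allyl-type terminal alkene (homodimerizing partner, in excess) and the vinyl group of the free tertiary allylic alcohol (non-homodimerizing partner) should give the E-alkene for steric reasons, the trisubstituted alkenes and the iodoalkene not engaging ruthenium and benzoquinone suppressing migration of the skipped diene.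

**Step 7**
Reactants: 15 (2E,5E,7S,10Z)-11-iodo-3,7-dimethyldodeca-2,5,10-triene-1,7-diol
Product: 16 (2E,5E,7S,10Z)-7-hydroxy-11-iodo-3,7-dimethyldodeca-2,5,10-trienal
Conditions: MnO2, CH2Cl2, rt
Reagents that add atoms: none
Why: MnO2 oxidizes only the primary allylic alcohol (the tertiary one cannot be oxidized) under neutral conditions that should not move the skipped C5=C6 alkene into conjugation.

**Step 8**
Reactants: 17 methyl acrylate; 18 3-(tert-butyldimethylsilyloxy)propanal
Product: 19 methyl 5-(tert-butyldimethylsilyloxy)-3-hydroxy-2-methylidenepentanoate (racemic)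
Conditions: DABCO (0.5 equiv), MeOH (few equiv), neat, rt
Reagents that add atoms: none
Why: Morita–Baylis–Hillman reaction, in which DABCO adds to the acrylate, the zwitterionic enolate adds to the aldehyde and elimination returns the amine; the carbinol centre is removed in step 9.

**Step 9**
Reactants: 19 methyl 5-(tert-butyldimethylsilyloxy)-3-hydroxy-2-methylidenepentanoate
Product: 20 methyl (Z)-2-(bromomethyl)-5-(tert-butyldimethylsilyloxy)pent-2-enoate
Conditions: NBS, Me2S, CH2Cl2, 0 °C → rt
Reagents that add atoms: N-bromosuccinimide, O=C1CCC(=O)N1Br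
Why: Bromide attacks the alkoxysulfonium salt of the Baylis–Hillman alcohol in SN2' fashion and gives the (Z)-2-(bromomethyl)alk-2-enoate (alkyl chain trans to the ester) under conditions mild enough for the silyl ether.

**Step 10**
Reactants: 16 (2E,5E,7S,10Z)-7-hydroxy-11-iodo-3,7-dimethyldodeca-2,5,10-trienal; 20 methyl (Z)-2-(bromomethyl)-5-(tert-butyldimethylsilyloxy)pent-2-enoate
Product: 22 (4S,5S)-4-[2-(tert-butyldimethylsilyloxy)ethyl]-5-[(1E,4E,6S,9Z)-6-hydroxy-10-iodo-2,6-dimethylundeca-1,4,9-trien-1-yl]-3-methylideneoxolan-2-one, via syn hydroxy ester 21 (not isolated)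
Conditions: CrCl2 (10 mol %), 1,8-bis[(R)-4-isopropyl-4,5-dihydrooxazol-2-yl]-3,6-diphenyl-9H-carbazole (12 mol %), Mn powder, Cp2ZrCl2, iPr2NEt (cat.), THF, rt; then PPTS (cat.), CH2Cl2, rt
Reagents that add atoms: none
Why: Catalytic asymmetric Nozaki–Hiyama 2-(alkoxycarbonyl)allylation, in which the trivalent allylchromium adds through its γ-carbon to the Re face of the enal (face set by the chiral tridentate ligand) in a Zimmerman–Traxler chair with the γ-substituent cis to CH2Cr axial, so that the syn adduct forms and lactonizes to the cis-lactone (C1 S, C14 S), the alkenyl iodide being inert without nickel.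

**Step 11**
Reactants: 22 cis-lactone silyl ether
Product: 23 (4S,5S)-4-(2-hydroxyethyl)-5-[(1E,4E,6S,9Z)-6-hydroxy-10-iodo-2,6-dimethylundeca-1,4,9-trien-1-yl]-3-methylideneoxolan-2-one
Conditions: HF·pyridine, pyridine, THF, 0 °C → rt
Reagents that add atoms: none
Why: Buffered HF·pyridine removes the primary silyl ether without touching the lactone, the exocyclic enoate, the tertiary allylic alcohol or the iodoalkene.

**Step 12**
Reactants: 23 lactone diol
Product: 24 seco iodo aldehyde: 2-[(2S,3S)-2-[(1E,4E,6S,9Z)-6-hydroxy-10-iodo-2,6-dimethylundeca-1,4,9-trien-1-yl]-4-methylidene-5-oxooxolan-3-yl]acetaldehyde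
Conditions: Dess–Martin periodinane, NaHCO3, CH2Cl2, 0 °C → rt
Reagents that add atoms: none
Why: Buffered Dess–Martin oxidation converts the primary alcohol into the aldehyde without epimerizing C14 or moving the exocyclic alkene, the tertiary alcohol being inert.

**Step 13**
Reactants: 24 seco iodo aldehyde
Product: 25 macrocyclic (10Z)-allylic alcohol (1S,7S,12R,14S; ring B closed on the cis-fused lactone ring A)
Conditions: CrCl2 (8 equiv), (S)-N-[2-(4-isopropyl-4,5-dihydrooxazol-2-yl)-6-methylphenyl]methanesulfonamide (8.8 equiv), Et3N, THF, rt; then NiCl2 (cat.), slow addition of 24 (syringe pump, final 2 mM), rt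
Reagents that add atoms: none
Why: Divalent chromium reduces NiCl2 to zerovalent nickel, which inserts into the C11–I bond with retention; transmetalation gives a trivalent alkenylchromium carrying the chiral oxazoline–sulfonamide ligand, which adds to the C12 aldehyde to give the chromium alkoxide, so the Z-geometry fixed in step 3 is carried into the ring. The closest known reaction type is the Ni/Cr-mediated (Nozaki–Hiyama–Kishi) alkenyl iodide–aldehyde macrocyclization in its ligand-controlled asymmetric form. Ring B (14-membered carbocycle) closes end-to-end by C11–C12 bond formation, formally a 14-exo-trig addition to the carbonyl, under high dilution. The new C12 stereocentre (R) is set by reagent control, the ligand-bound chromium delivering the alkenyl group to the Si face of the aldehyde, since 1,3-induction from C14 is weak. The step needs chemoselectivity for the aldehyde over the lactone carbonyl, the exocyclic enoate and the free tertiary alcohol, which the weakly basic, aldehyde-selective organochromium secures, and it needs cyclization over oligomerization, which slow addition and the conformational restriction by the cis-lactone and the three alkenes of the seco chain secure.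

**Step 14**
Reactants: 25 macrocyclic (10Z)-allylic alcohol
Product: 26 erythro 10,11-epoxy-7,12-diol (oxirane ring C; 12R)
Conditions: Ti(OiPr)4, D-(−)-diisopropyl tartrate, t-BuOOH, 4 Å MS, CH2Cl2, −20 °C
Reagents that add atoms: tert-butyl hydroperoxide, CC(C)(C)OO
Why: Sharpless asymmetric epoxidation in its matched stoichiometric form, in which titanium bound to the C12 alkoxide delivers oxygen to C10=C11 on the face preferred by D-(−)-tartrate, which is the face erythro to the (12R)-carbinol (the fast-reacting carbinol sense for this tartrate), while the tertiary C7 alcohol with the disubstituted C5=C6 alkene, the C2=C3 alkene and the electron-poor exocyclic alkene should react far more slowly.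

**Step 15**
Reactants: 26 erythro 10,11-epoxy-7,12-diol
Product: 27 target CNP0288879.2 (12-acetate)
Conditions: Ac2O, pyridine, DMAP (cat.), CH2Cl2, 0 °C → rt
Reagents that add atoms: acetic anhydride, CC(=O)OC(C)=O
Why: DMAP-catalysed O-acetylation of the secondary C12 hydroxyl is much faster than that of the tertiary C7 hydroxyl and proceeds with retention, the oxirane and the lactone being stable to these conditions.

**Compound list**
1 | (S)-linalool | C=C[C@@](C)(O)CCC=C(C)C | starting material
2 | (3S)-3,7-dimethyl-3-(triethylsilyloxy)octa-1,6-diene | C=C[C@@](C)(O[Si](CC)(CC)CC)CCC=C(C)C | intermediate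
3 | secondary ozonide (1,2,4-trioxolane) of 2 at C6=C7 | C=C[C@@](C)(O[Si](CC)(CC)CC)CCC1OOC(C)(C)O1 | intermediate (not isolated)
4 | (S)-4-methyl-4-(triethylsilyloxy)hex-5-enal | C=C[C@@](C)(O[Si](CC)(CC)CC)CCC=O | intermediate
5 | ethyltriphenylphosphonium bromide | CC[P+](c1ccccc1)(c1ccccc1)c1ccccc1.[Br-] | starting material
6 | ethylidenetriphenylphosphorane | CC=P(c1ccccc1)(c1ccccc1)c1ccccc1 | intermediate (not isolated)
7 | (1-iodoethyl)triphenylphosphonium iodide | CC(I)[P+](c1ccccc1)(c1ccccc1)c1ccccc1.[I-] | intermediate (not isolated)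
8 | (1-iodoethylidene)triphenylphosphorane | CC(I)=P(c1ccccc1)(c1ccccc1)c1ccccc1 | intermediate (not isolated)
9 | (3S,6Z)-7-iodo-3-methyl-3-(triethylsilyloxy)octa-1,6-diene | C=C[C@@](C)(O[Si](CC)(CC)CC)CC/C=C(/C)I | intermediate
10 | (3S,6Z)-7-iodo-3-methylocta-1,6-dien-3-ol | C=C[C@@](C)(O)CC/C=C(/C)I | intermediate
11 | pent-1-en-4-yne | C=CCC#C | starting material
12 | dimethyl[(E)-2-methylpenta-1,4-dien-1-yl]alane | C=CC/C(C)=C/[Al](C)C | intermediate (not isolated)
13 | lithium butyl(dimethyl)[(E)-2-methylpenta-1,4-dien-1-yl]alanate | [Li+].CCCC[Al-](C)(C)/C=C(\C)CC=C | intermediate (not isolated)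
14 | (E)-3-methylhexa-2,5-dien-1-ol | OC/C=C(\C)CC=C | intermediate
15 | (2E,5E,7S,10Z)-11-iodo-3,7-dimethyldodeca-2,5,10-triene-1,7-diol | OC/C=C(\C)C/C=C/[C@@](C)(O)CC/C=C(/C)I | intermediate
16 | (2E,5E,7S,10Z)-7-hydroxy-11-iodo-3,7-dimethyldodeca-2,5,10-trienal | O=C/C=C(\C)C/C=C/[C@@](C)(O)CC/C=C(/C)I | intermediate
17 | methyl acrylate | C=CC(=O)OC | starting material
18 | 3-(tert-butyldimethylsilyloxy)propanal | O=CCCO[Si](C)(C)C(C)(C)C | starting material
19 | methyl 5-(tert-butyldimethylsilyloxy)-3-hydroxy-2-methylidenepentanoate (racemic) | C=C(C(=O)OC)C(O)CCO[Si](C)(C)C(C)(C)C | intermediate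
20 | methyl (Z)-2-(bromomethyl)-5-(tert-butyldimethylsilyloxy)pent-2-enoate | COC(=O)/C(CBr)=C/CCO[Si](C)(C)C(C)(C)C | intermediate
21 | syn hydroxy ester (C1 S, C14 S), open-chain precursor of the lactone | C=C(C(=O)OC)[C@H](CCO[Si](C)(C)C(C)(C)C)[C@@H](O)/C=C(\C)C/C=C/[C@@](C)(O)CC/C=C(/C)I | intermediate (not isolated)
22 | (4S,5S)-cis-lactone silyl ether | C=C1C(=O)O[C@@H](/C=C(\C)C/C=C/[C@@](C)(O)CC/C=C(/C)I)[C@H]1CCO[Si](C)(C)C(C)(C)C | intermediate
23 | (4S,5S)-cis-lactone diol | C=C1C(=O)O[C@@H](/C=C(\C)C/C=C/[C@@](C)(O)CC/C=C(/C)I)[C@H]1CCO | intermediate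
24 | seco iodo aldehyde (key-step precursor) | C=C1C(=O)O[C@@H](/C=C(\C)C/C=C/[C@@](C)(O)CC/C=C(/C)I)[C@H]1CC=O | intermediate
25 | 14-membered (10Z)-allylic alcohol, 12R (key-step product) | C=C1C(=O)O[C@H]2/C=C(\C)C/C=C/[C@@](C)(O)CC/C=C(/C)[C@H](O)C[C@@H]12 | intermediate
26 | erythro 10,11-epoxy-7,12-diol | C=C1C(=O)O[C@H]2/C=C(\C)C/C=C/[C@@](C)(O)CC[C@@H]3O[C@]3(C)[C@H](O)C[C@@H]12 | intermediate
27 | CNP0288879.2 | C=C1C(=O)O[C@H]2/C=C(\C)C/C=C/[C@@](C)(O)CC[C@@H]3O[C@]3(C)[C@H](OC(C)=O)C[C@@H]12 | target

**Step count**
Total steps: 15. Longest linear sequence: 12 steps (1–4, 6, 7, 10–15).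

**Three steps most likely to fail**

Step 13 (key step). Facial selectivity at the C12 aldehyde may be eroded if the strain of the ring-closing transition state overrides the chromium ligand, and intermolecular coupling competes at practical concentrations. The fallback sets out from 24 and comes back at 25. The closure is run without chiral ligand (CrCl2, NiCl2 cat., DMSO, rt, high dilution), which should give 25 together with its C12 epimer, the (12S)-allylic alcohol F1. The mixture is oxidized with Dess–Martin periodinane to the macrocyclic (10Z)-enone F2. Corey–Bakshi–Shibata reduction with the (S)-methyl oxazaborolidine and catecholborane, the α-methylalkenyl group acting as the large substituent, then sets C12 by reagent control and returns 25.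

Step 14. Oxygen may be delivered to the wrong face of C10=C11, because A(1,3) strain between C13 and the cis ring carbon C9 disfavours the tartrate-matched erythro transition state; the tertiary C7 alkoxide may also direct epoxidation of C5=C6. The fallback sets out from 25 and comes back at 27, leaving out 26. Compound 25 is oxidized to the (10Z)-enone F2 and reduced with the (R)-methyl oxazaborolidine and catecholborane to the (12S)-allylic alcohol F1. Hydroxyl-directed epoxidation with Ti(OiPr)4 and t-BuOOH without tartrate then follows the A(1,3)-controlled threo mode, which for this epimer is the oxirane face of the target, and gives the threo epoxy alcohol F3. Mitsunobu reaction with acetic acid (PPh3, DIAD) installs the acetate with inversion at C12 and gives 27.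

Step 10. Enantio- and diastereofacial control by the chromium catalyst may be insufficient on the β,β-disubstituted enal, and the skipped C5=C6 alkene may migrate into conjugation under the reaction conditions. The fallback sets out from 16 and 20 and comes back at 22. Indium-mediated Barbier allylation (indium powder, THF/H2O, rt) is syn-selective for (Z)-2-(bromomethyl)alk-2-enoates but exerts no absolute control, and should give 21 together with the (1R,14R) syn hydroxy ester F4. Lactonization (PPTS, CH2Cl2) gives 22 and the (4R,5R) cis-lactone F5. These are diastereomers through the fixed C7 centre and are separated by preparative HPLC.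

**Further compounds**
F1 | step 13 | (12S)-allylic alcohol, C12 epimer of 25 | C=C1C(=O)O[C@H]2/C=C(\C)C/C=C/[C@@](C)(O)CC/C=C(/C)[C@@H](O)C[C@@H]12
F2 | step 13 | macrocyclic (10Z)-enone (C12 ketone) | C=C1C(=O)O[C@H]2/C=C(\C)C/C=C/[C@@](C)(O)CC/C=C(/C)C(=O)C[C@@H]12
F3 | step 14 | threo 10,11-epoxy-7,12-diol (12S) | C=C1C(=O)O[C@H]2/C=C(\C)C/C=C/[C@@](C)(O)CC[C@@H]3O[C@]3(C)[C@@H](O)C[C@@H]12
F4 | step 10 | (1R,14R) syn hydroxy ester, diastereomer of 21 | C=C(C(=O)OC)[C@@H](CCO[Si](C)(C)C(C)(C)C)[C@H](O)/C=C(\C)C/C=C/[C@@](C)(O)CC/C=C(/C)I
F5 | step 10 | (4R,5R) cis-lactone silyl ether, diastereomer of 22 | C=C1C(=O)O[C@H](/C=C(\C)C/C=C/[C@@](C)(O)CC/C=C(/C)I)[C@@H]1CCO[Si](C)(C)C(C)(C)C
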